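An equilibrium cannot shift with a catalyst, yet on one charge of L and J the last G reading moves from 0.241 M in the spring run to 0.301 M in the autumn run, with E raised from 0.00120 M to 0.00180 M. Nor is J short: the spring run holds 1.80 M of it against 0.600 M of L.

| flask | L | J | E | time |
|---|---|---|---|---|
| spring | 0.600 M | 1.80 M | 0.00120 M |  |
| dawn | 0.240 M | 1.44 M | 0.00120 M |  |
| noon | 1.80 M | 1.80 M | 0.00120 M |  |
| autumn | 0.600 M | 1.80 M | 0.00180 M |  |
| winter | 0.600 M | 1.80 M | 0.00290 M | 140 min |

- spring run (time / min: [G] / M): 23: 0.115; 47: 0.182; 70: 0.201; 93: 0.227; 120: 0.244; 140: 0.241
- dawn run (time / min: [G] / M): 23: 0.054; 47: 0.081; 70: 0.098; 93: 0.092; 120: 0.101; 140: 0.111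
- noon run (time / min: [G] / M): 23: 0.298; 47: 0.415; 70: 0.482; 93: 0.509; 120: 0.524; 140: 0.537
- autumn run (time / min: [G] / M): 23: 0.160; 47: 0.238; 70: 0.277; 93: 0.282; 120: 0.295; 140: 0.301

(readings scatter by 0.005 M)

* how the opening rate goes with [L] round the charge of the spring run: the exponent of the rate at two percent of L gone to G (one fixed amount of G, the same in the runs compared)
* how the opening rate goes with [E] round the charge of the spring run: the exponent of the rate at two percent of L gone to G
* G in the winter run at 140 min, as a share of the L charged

- Overall: L + J -> G, with E as catalyst.
- Constant volume, constant temperature.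
- An order is taken over about fifteen percent of the charge, up and down.

The first readings come first. Noon over spring reads 2.59 for a factor of 3.00 in L at equal J, and autumn over spring reads 1.39 for a factor of 1.50 in E. Each ratio is of G already made, with L partly used, and each stays near its factor. So this reckoning takes G as forming roughly as [E][L], first order in each.

The L missing from G must leave by another route. Suppose that route needs no E. Then Y, the share of charged L ending as G (the selectivity), is E/(E + Ec). Here Ec is the crossover charge, the charge of E at which L goes to G and to loss at equal rates, so Ec = E(1 − Y)/Y.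

The last row of each table can now be read, since spring's final readings, 0.244 M and 0.241 M, agree within the scatter. Spring gives 1.79 mM. Autumn, with more E, gives 1.79 mM, so Ec reads alike at these two charges of E. Dawn, with less J as well as less L, gives 1.39 mM. Noon, at the J of the spring run, gives 2.82 mM: Ec in noon is larger than in spring, so part of the loss climbs with [L] faster than first order.

The winter run has spring's L and J, so spring's Ec carries over. With 0.00290 M of E, this reckoning gives Y = 61.9%.

The forecast, which differs from this reckoning in the order in L, gives 0.8 for L, 1 for E and 60% for winter, holding that “the catalyst is dying”.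

The simulation gives 1.0 for L, 1.0 for E and 62.2% for winter.

    E + L → Ju + Q (10.44 M⁻¹ min⁻¹)
    Ju + J → G + E (97.20 M⁻¹ min⁻¹)
    L → Ek (0.01230 min⁻¹)
    2 L → Gy (0.009780 M⁻¹ min⁻¹)

The winter result puts Ec at 1.76 mM, against the carried 1.79 mM. The main reason for the winter shortfall is the reaction of L to Ek. Its part of Ec is 0.0123 min⁻¹ over 10.4 M⁻¹ min⁻¹, or 1.18 mM. Removing that part leaves 0.609 mM for the pairing of L to Gy, so a winter run without L → Ek should reach Y = 82.6%. The simulated winter run without that step reaches 83.1%.

The readings were computed from invented constants.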